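The number to hold against this flask's charge of 0.026 M of solid substrate is how much the solution can take up, and two chemists disagree on whether that limit matters here.

| flask | solid substrate | remark | time |
|---|---|---|---|
| Saturday's | 0.017 M | run made earlier |  |
| Tuesday's | 0.039 M | run made earlier |  |
| flask | 0.026 M |  | 10 d |

| run | time / d | target / % | isomer of the product / % |
|---|---|---|---|
| Saturday's | 1.04 | 34.3 | 5.6 |
| Saturday's | 2.08 | 34.3 | 5.9 |
| Saturday's | 3.00 | 33.9 | 5.2 |
| Saturday's | 4.00 | 34.1 | 5.4 |
| Saturday's | 5.00 | 33.8 | 5.3 |
| Saturday's | 6.00 | 34.1 | 4.8 |
| Tuesday's | 0.500 | 16.8 | 2.8 |
| Tuesday's | 0.833 | 17.1 | 2.8 |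
| Tuesday's | 1.25 | 17.0 | 3.2 |
| Tuesday's | 2.00 | 17.4 | 2.4 |
| Tuesday's | 4.00 | 17.3 | 3.0 |
| Tuesday's | 6.00 | 17.4 | 2.3 |

(readings scatter by 0.3 percentage points)

- solid substrate is a solid; its amount is given per volume of the solution
- what was read earlier has a scatter of 0.3 percentage points, one standard deviation
- reactions considered so far: starting material <-> target; target <-> isomer of the product; isomer of the product <-> starting material; solid substrate <-> starting material
- at the start none of the solid substrate is in solution

- share of target in target plus isomer of the product at 1.0 h
- share of target in target plus isomer of the product at 10 d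
- which of target and isomer of the product there is more of at 10 d

The first chemist reads percentages. Target in Saturday's run stays flat at 34.1% of the charge, and she takes that as the yield of the recipe, so she expects the same percentage in the new flask.

The second chemist reads concentrations. Saturday's [target] is 0.00579 M, while Tuesday's, from a mean of 17.2%, is 0.00669 M. The concentration rose by a small step, yet the percentage fell to half. He therefore holds that solid stayed undissolved on Tuesday but not on Saturday, so Saturday's solution shows how dissolved material divides, with target as 34.1% of it. Tuesday's [target] divided by that fraction gives 0.0196 M, the total dissolved concentration these solutions hold while solid is present, a solubility limit counted over the dissolved forms. Saturday's charge lies below it and Tuesday's above it, as his reading requires.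

The share does not divide them: it reads 86.4% on Saturday and 86.2% on Tuesday.

I side with him. This flask's charge exceeds the capacity, so I expect target at 25.7% of the charge and 24.6% still solid. The earliest reading comes at 0.500 d, so I put no figure on 1.0 h.

The forecast gives 75% at 1.0 h, which it calls a guess, and 86.3% at 10 d with target ahead, since “the ratio is unaffected”.

The simulation gives 78.7% at 1.0 h and 86.2% at 10 d, with target at 25.8% of the charge against 4.14% of isomer of the product.

    starting material ⇌ target (K = 0.560, k = 0.740 h⁻¹)
    target ⇌ isomer of the product (K = 0.160, k = 0.110 h⁻¹)
    isomer of the product ⇌ starting material (k = 7.00 h⁻¹)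
    solid substrate ⇌ starting material, rate k4*(cs4 - [starting material]) while solid is left; crystals form when [starting material] > cs4 (solubility = 12.0 mM, k = 0.460 h⁻¹)

In this flask starting material and target relax with a half-life of 0.336 h, and target passes forward into isomer of the product with a half-life of 0.26 d, both short against 10 d. The flask reads the same at 1.00 d and 100 d, target 25.8% beside 23.9% solid, the picture the capacity 0.0196 M gave. A neighbour flask charged with 0.0065 M lies below the capacity, which gives no solid and Saturday's 34.1%, her percentage. It ends with 0% solid and target at 33.9%.

The runs stem from a simulated flask for an exercise, noise included.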